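The readings stem from a simulated flask with made-up constants; scatter was added.

- At early times the spring run already showed a hole in its balance: 0.833 h in, starting material had lost 9.00% of the charge and product stood at 0%, while the noon run, with 80.8 times the second catalyst, already read 8% of product.

| setting | spring | noon | ochre | grey | violet | blue | green |
|---|---|---|---|---|---|---|---|
| starting material | 20 mM | 20 mM | 20 mM | 20 mM | 20 mM | 20 mM | 20 mM |
| coupling partner | 36 mM | 36 mM | 36.0 mM | 36.0 mM | 36.0 mM | 36.0 mM | 36.0 mM |
| free catalyst | 20 µM | 20 µM | 20 µM | 20 µM | 20 µM | 20 µM | 20 µM |
| second catalyst | 0.026 mM | 2.1 mM | 0.020 mM | 0.060 mM | 0.20 mM | 0.60 mM | 1.5 mM |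
| added ligand | 12 µM | 12 µM | 12 µM | 12 µM | 12 µM | 12 µM | 12 µM |
| remark | run made earlier | run made earlier |  |  |  |  |  |
| time |  |  | 20 h | 20 h | 20 h | 20 h | 20 h |

- spring (time / h: product / %, starting material / %): 0.833: 0, 91; 2.50: 4, 80; 5.00: 6, 65; 8.00: 14, 54; 10.0: 21, 47
- noon (time / h: product / %, starting material / %): 0.833: 8, 96; 1.50: 10, 89; 3.00: 17, 81; 5.00: 32, 70; 10.0: 55, 47

(each reading ± 2 percentage points)

- the earlier runs were read with a standard deviation of 2 percentage points
- "hardly changes" means that all values lie within two and a half points (for a concentration: within two and a half percent of the largest)

- amount of product at the end, in percent of the starting material charged for ochre, grey, violet, blue, green, in this order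
- the shape of the row from first to last (hardly changes / rises all the way / falls all the way / rises, then falls / falls, then rises)

- Both runs had 47% of starting material left at 10.0 h, so I took its loss as first order and blind to the second catalyst, with a constant of 0.0755 /h.
- I called the gap the material that had left the starting material and had not yet appeared as product. In spring it read 9.00%, 16.0%, 29.0%, 32.0% and 32.0%, while in noon starting material and product summed to 102% at 10.0 h, which is no gap within the scatter.
- I took product to come out of the gap, but the gap in spring rose over the early readings, so I replaced its curve by its mean over the 10.0 h, 23.6%.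
- The drain constant, the fraction of the gap turned into product per hour (a pseudo-first-order constant), is then spring's 21% of product over that mean and those hours: 0.0889 /h, a reading that carries the scatter.
- I assumed it scales with the second catalyst, which gave ochre 0.0684 /h and grey 0.205 /h.
- Two first-order steps in series then gave me 42.1% for ochre and 66.0% for grey, with the later flasks climbing towards the 77.9% of starting material that I reckoned lost by 20 h.
- The forecast gave 44%, 67%, 75%, 77% and 77%, shape rises all the way, adding “Nothing suggests a fall at high loading”. Its first two values stand a little above mine.
- The flasks gave 38.2%, 61.4%, 73.2%, 76.1% and 76.9%: rises all the way.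

    starting material + free catalyst → free catalyst + open intermediate (k = 4600 /M/h)
    second catalyst + open intermediate ⇌ catalyst intermediate (K = 1.10 /M, k = 8900 /M/h)
    coupling partner + catalyst intermediate → second catalyst + product (k = 1.30 × 10⁵ /M/h)
    free catalyst + added ligand ⇌ idle complex, settled at all times (K = 29000 /M)

- At 20.0 h ochre still held 39.2% as open intermediate, which is the gap by its name, beside 22.6% of starting material. Taking product gained from 10.0 h to 20 h over the mean open intermediate and those hours, ochre's drain constant came to 0.0605 /h, less than the 0.0684 /h scaled from spring. The same count on grey gave 0.163 /h against 0.205 /h.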